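**Assumption:** the SMILES is read as the trans-(2R,3S)-dihydrobenzofuran (C-2 aryl and C-3 CH2OH on opposite faces); benzyl and methoxymethyl (MOM) groups serve as temporary protection.

## Retrosynthetic overview

1. The pyranone ring (ring C) of the flavonol is formed last, by acid cyclodehydration of a 2-benzyloxy-1,3-diketone, followed by O-debenzylation.
2. Key disconnection: the diketone C–C bond, made by a crossed Claisen coupling of a dihydrobenzofuran-4-carboxylic acid (as its acyl imidazolide) with the lithium enolate of an α-benzyloxy phloroglucinol ketone.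
3. Acid half: CO2H from ArBr; the dihydrofuran ring (formed first) by acid-mediated phenol capture of a benzylic cation in a 1,3-diol from an Evans syn-aldol (C-3 from the auxiliary, C-2 trans by thermodynamic control).
4. Both aldol partners come from catechol: O-benzylvanillin, and a 6-bromo-2,3-bis(MOM-oxy)phenylacetic acid (ortho-lithiation/ethylene oxide, bromination, oxidation).
5. Ketone half from resorcinol (Ir C–H borylation/oxidation to a phloroglucinol tris-MOM ether, ortho-lithiation) and a glycolate-derived Weinreb amide.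

## Route

Step 1
Reactants: 1 catechol
Product: 2 2-methoxyphenol (guaiacol)
Conditions: MeI (1.0 equiv), K2CO3 (1.0 equiv), acetone, reflux; distil
Reagents that add atoms: iodomethane, CI
Why: Williamson O-methylation with one equivalent of MeI gives mainly the mono-ether, which is separated from catechol and veratrole by distillation.

Step 2
Reactants: 2 2-methoxyphenol
Product: 3 4-bromo-2-methoxyphenol
Conditions: NBS (1.0 equiv), MeCN, 0 °C
Reagents that add atoms: N-bromosuccinimide, O=C1CCC(=O)N1Br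
Why: Electrophilic aromatic bromination goes para to the free OH, the strongest donor on the ring.

Step 3
Reactants: 3 4-bromo-2-methoxyphenol
Product: 4 1-(benzyloxy)-4-bromo-2-methoxybenzene
Conditions: BnBr, K2CO3, DMF, rt
Reagents that add atoms: benzyl bromide, BrCc1ccccc1
Why: Williamson etherification of the phenoxide protects the phenol before organolithium chemistry.

Step 4
Reactants: 4 1-(benzyloxy)-4-bromo-2-methoxybenzene
Product: 6 4-(benzyloxy)-3-methoxybenzaldehyde, via aryllithium 5 (not isolated)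
Conditions: n-BuLi, THF, −78 °C; DMF, −78 °C to rt; H2O
Reagents that add atoms: N,N-dimethylformamide, CN(C)C=O
Why: Fast bromine–lithium exchange at −78 °C followed by Bouveault formylation with DMF gives the aldehyde without touching the benzyl ether.

Step 5
Reactants: 1 catechol
Product: 7 1,2-bis(methoxymethoxy)benzene
Conditions: NaH (2.4 equiv), MOMCl (2.4 equiv), DMF, 0 °C to rt
Reagents that add atoms: chloromethyl methyl ether, COCCl
Why: Double O-alkylation of the bis-phenoxide installs MOM acetals that also serve as ortho-directing groups.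

Step 6
Reactants: 7 1,2-bis(methoxymethoxy)benzene; 8 ethylene oxide
Product: 10 2-[2,3-bis(methoxymethoxy)phenyl]ethan-1-ol, via aryllithium 9 (not isolated)
Conditions: n-BuLi, TMEDA, THF, 0 °C, 1 h; then 8 (3 equiv), −78 °C to rt; H2O
Reagents that add atoms: none
Why: Directed ortho-metalation next to OMOM followed by SN2 opening of the epoxide by the aryllithium adds the two-carbon chain.

Step 7
Reactants: 10 2-[2,3-bis(methoxymethoxy)phenyl]ethan-1-ol
Product: 11 2-[6-bromo-2,3-bis(methoxymethoxy)phenyl]ethan-1-ol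
Conditions: NBS (1.0 equiv), MeCN, 0 °C, dark
Reagents that add atoms: N-bromosuccinimide, O=C1CCC(=O)N1Br
Why: Electrophilic bromination goes para to the 3-OMOM group, because the doubly flanked 2-OMOM is twisted out of conjugation (as in 2,3-dialkoxytoluenes and 2,3-dimethoxybenzaldehyde).

Step 8
Reactants: 11 2-[6-bromo-2,3-bis(methoxymethoxy)phenyl]ethan-1-ol
Product: 12 2-[6-bromo-2,3-bis(methoxymethoxy)phenyl]acetic acid
Conditions: TEMPO (0.2 equiv), PhI(OAc)2 (2.2 equiv), MeCN/H2O 1:1, rt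
Reagents that add atoms: water, O
Why: Oxoammonium (TEMPO) oxidation gives the aldehyde, whose hydrate is oxidised on to the acid under near-neutral conditions that spare the MOM acetals.

Step 9
Reactants: 12 2-[6-bromo-2,3-bis(methoxymethoxy)phenyl]acetic acid
Product: 14 (4R)-4-benzyl-3-{2-[6-bromo-2,3-bis(methoxymethoxy)phenyl]acetyl}-1,3-oxazolidin-2-one, via mixed pivalic anhydride 13 (not isolated)
Conditions: PivCl, Et3N, THF, −20 °C; then (R)-4-benzyl-1,3-oxazolidin-2-one, LiCl, −20 °C to rt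
Reagents that add atoms: (R)-4-benzyl-1,3-oxazolidin-2-one, O=C1N[C@H](Cc2ccccc2)CO1
Why: The mixed anhydride is attacked at the less hindered arylacetyl carbonyl by the LiCl-activated oxazolidinone, giving the Evans imide.

Step 10
Reactants: 14 (4R)-4-benzyl-3-{2-[6-bromo-2,3-bis(methoxymethoxy)phenyl]acetyl}-1,3-oxazolidin-2-one; 6 4-(benzyloxy)-3-methoxybenzaldehyde
Product: 16 (4R)-4-benzyl-3-{(2R,3R)-3-[4-(benzyloxy)-3-methoxyphenyl]-2-[6-bromo-2,3-bis(methoxymethoxy)phenyl]-3-hydroxypropanoyl}-1,3-oxazolidin-2-one, via dibutylboron enolate 15 (not isolated)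
Conditions: Bu2BOTf (1.2 equiv), i-Pr2NEt (1.4 equiv), CH2Cl2, −78 to 0 °C; 6 (1.2 equiv), −78 to 0 °C; pH 7 buffer, MeOH, 30% H2O2, 0 °C
Reagents that add atoms: none
Why: Evans syn-aldol, in which the Z-boron enolate reacts through a Zimmerman–Traxler chair on the face away from the auxiliary benzyl group, setting the α-carbon (future C-3) as R and the carbinol as R.

Step 11
Reactants: 16 the syn-aldol imide
Product: 17 (1R,2S)-1-[4-(benzyloxy)-3-methoxyphenyl]-2-[6-bromo-2,3-bis(methoxymethoxy)phenyl]propane-1,3-diol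
Conditions: LiBH4, MeOH (2 equiv), THF, 0 °C
Reagents that add atoms: none
Why: Reductive cleavage of the imide by borohydride releases the auxiliary and gives the primary alcohol without touching either stereocentre (the α-descriptor changes from R to S only through CIP priorities).

Step 12
Reactants: 17 the 1,3-diol
Product: 19 (2R,3S)-2-[4-(benzyloxy)-3-methoxyphenyl]-4-bromo-3-(hydroxymethyl)-2,3-dihydro-1-benzofuran-7-ol, via MOM-free tetrol 18 (not isolated)
Conditions: 2 M HCl in MeOH/THF, 0 to 35 °C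
Reagents that add atoms: none
Why: Acetal methanolysis frees the catechol and the p-benzyloxybenzylic alcohol ionises and is captured by the adjacent phenol (SN1 5-exo cycloetherification), so C-3 from step 10 is untouched and directs C-2 to the thermodynamically favoured trans (2R,3S) isomer.

Step 13
Reactants: 19 the bromo phenol alcohol
Product: 20 (2R,3S)-2-[4-(benzyloxy)-3-methoxyphenyl]-4-bromo-7-(methoxymethoxy)-3-[(methoxymethoxy)methyl]-2,3-dihydro-1-benzofuran
Conditions: NaH (2.5 equiv), MOMCl (2.5 equiv), THF/DMF, 0 °C to rt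
Reagents that add atoms: chloromethyl methyl ether, COCCl
Why: Williamson-type alkylation of the phenoxide and the alkoxide masks both acidic OH groups for the lithiation and the enolate coupling.

Step 14
Reactants: 20 the bis-MOM aryl bromide
Product: 22 (2R,3S)-2-[4-(benzyloxy)-3-methoxyphenyl]-7-(methoxymethoxy)-3-[(methoxymethoxy)methyl]-2,3-dihydro-1-benzofuran-4-carboxylic acid, via aryllithium 21 (not isolated)
Conditions: t-BuLi (2.05 equiv), THF, −78 °C, 10 min; CO2 (g), −78 °C to rt; cold 1 M HCl to pH 3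
Reagents that add atoms: carbon dioxide, O=C=O
Why: Bromine–lithium exchange is much faster than any deprotonation at −78 °C, and carboxylation of the aryllithium gives the acid with both stereocentres (neither acidic nor adjacent to the anion) intact.

Step 15
Reactants: 23 methyl glycolate
Product: 24 methyl 2-(benzyloxy)acetate
Conditions: benzyl 2,2,2-trichloroacetimidate (1.2 equiv), TfOH (5 mol%), CH2Cl2/cyclohexane, 0 °C to rt
Reagents that add atoms: benzyl 2,2,2-trichloroacetimidate, N=C(OCc1ccccc1)C(Cl)(Cl)Cl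
Why: Acid-catalysed benzyl transfer from the trichloroacetimidate etherifies the α-hydroxy ester without the base that would cause self-condensation.

Step 16
Reactants: 24 methyl 2-(benzyloxy)acetate
Product: 25 2-(benzyloxy)-N-methoxy-N-methylacetamide
Conditions: MeNH(OMe)·HCl (1.5 equiv), i-PrMgCl (3.0 equiv), THF, −20 to 0 °C; 1 M HCl
Reagents that add atoms: N,O-dimethylhydroxylamine hydrochloride, CNOC.Cl
Why: The chloromagnesium amide formed in the flask attacks the ester and the chelated tetrahedral adduct collapses on work-up to the Weinreb amide.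

Step 17
Reactants: 26 resorcinol
Product: 27 1,3-bis(methoxymethoxy)benzene
Conditions: NaH (2.4 equiv), MOMCl (2.4 equiv), DMF, 0 °C to rt
Reagents that add atoms: chloromethyl methyl ether, COCCl
Why: Bis-MOM protection gives an ether with no unhindered aryl C–H other than C-5, as needed for the borylation.

Step 18
Reactants: 27 1,3-bis(methoxymethoxy)benzene
Product: 29 3,5-bis(methoxymethoxy)phenol, via arylboronic pinacol ester 28 (not isolated)
Conditions: [Ir(OMe)(cod)]2 (1.5 mol%), 4,4'-di-tert-butyl-2,2'-bipyridine (3 mol%), B2pin2 (0.55 equiv), THF, 80 °C; then aq NaOH, 30% H2O2, 0 °C to rt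
Reagents that add atoms: hydrogen peroxide, OO
Why: Sterically controlled iridium-catalysed C–H borylation hits the only C–H with no ortho substituent (C-5), and peroxide oxidation of the C–B bond (1,2-aryl shift) gives the phenol.

Step 19
Reactants: 29 3,5-bis(methoxymethoxy)phenol
Product: 30 1,3,5-tris(methoxymethoxy)benzene
Conditions: NaH (1.2 equiv), MOMCl (1.2 equiv), DMF, 0 °C to rt
Reagents that add atoms: chloromethyl methyl ether, COCCl
Why: O-alkylation of the phenoxide gives the C3-symmetric tris-ether, in which all three ring C–H positions are equivalent for lithiation.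

Step 20
Reactants: 30 1,3,5-tris(methoxymethoxy)benzene; 25 2-(benzyloxy)-N-methoxy-N-methylacetamide
Product: 32 2-(benzyloxy)-1-[2,4,6-tris(methoxymethoxy)phenyl]ethan-1-one, via aryllithium 31 (not isolated)
Conditions: n-BuLi (1.1 equiv), THF, 0 °C to rt, 1 h; 25 (1.2 equiv), −78 to 0 °C; H2O
Reagents that add atoms: none
Why: Directed ortho-metalation between two OMOM groups followed by Weinreb ketone synthesis (a stable chelated adduct prevents over-addition) gives the aryl ketone with unambiguous regiochemistry.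

Step 21
Reactants: 22 the dihydrobenzofuran-4-carboxylic acid; 32 2-(benzyloxy)-1-[2,4,6-tris(methoxymethoxy)phenyl]ethan-1-one
Product: 35 2-(benzyloxy)-1-{(2R,3S)-2-[4-(benzyloxy)-3-methoxyphenyl]-7-(methoxymethoxy)-3-[(methoxymethoxy)methyl]-2,3-dihydro-1-benzofuran-4-yl}-3-[2,4,6-tris(methoxymethoxy)phenyl]propane-1,3-dione (keto/enol and C-2 epimer mixture), via acyl imidazolide 33 (not isolated), via lithium enolate 34 (not isolated)
Conditions: 22, CDI (1.1 equiv), THF, rt, 1 h; separately 32 (2.2 equiv), LiN(SiMe3)2 (2.2 equiv), THF, −78 °C; combine, −78 to 0 °C; AcOH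
Reagents that add atoms: none
Why: Crossed Claisen condensation, in which the ketone lithium enolate is C-acylated by the acyl imidazolide and a second equivalent of enolate deprotonates the diketone, so no free amide base is present to attack the benzylic C-3–H.

Step 22
Reactants: 35 the 1,3-diketone
Product: 37 3-(benzyloxy)-2-{(2R,3S)-2-[4-(benzyloxy)-3-methoxyphenyl]-7-hydroxy-3-(hydroxymethyl)-2,3-dihydro-1-benzofuran-4-yl}-5,7-dihydroxy-4H-chromen-4-one, via MOM-free diketone 36 (not isolated)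
Conditions: 3 M aq HCl/MeOH/THF (1:4:2), 50 °C
Reagents that add atoms: none
Why: Acetal methanolysis removes all five MOM groups and the freed ortho-phenol adds to the aroyl carbonyl and dehydrates (chromone cyclodehydration as in a Baker–Venkataraman endgame); the symmetric ring A makes the closure regiochemically unambiguous.

Step 23
Reactants: 37 the dibenzyl flavonol
Product: 38 2-[(2R,3S)-7-hydroxy-2-(4-hydroxy-3-methoxyphenyl)-3-(hydroxymethyl)-2,3-dihydro-1-benzofuran-4-yl]-3,5,7-trihydroxy-4H-chromen-4-one (target)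
Conditions: H2 (1 atm), 10% Pd/C, EtOAc/MeOH, rt, stop at full conversion
Reagents that add atoms: none
Why: Hydrogenolysis of the aryl benzyl ether and the enol benzyl ether is fast at 1 atm, so the cyclic benzylic C-2–O bond and the chromone double bond are not reduced.

## Compound list

1 | catechol (benzene-1,2-diol) | Oc1ccccc1O | starting material
2 | 2-methoxyphenol | COc1ccccc1O | intermediate
3 | 4-bromo-2-methoxyphenol | COc1cc(Br)ccc1O | intermediate
4 | 1-(benzyloxy)-4-bromo-2-methoxybenzene | COc1cc(Br)ccc1OCc1ccccc1 | intermediate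
5 | [4-(benzyloxy)-3-methoxyphenyl]lithium | [Li]c1ccc(OCc2ccccc2)c(OC)c1 | intermediate
6 | 4-(benzyloxy)-3-methoxybenzaldehyde | COc1cc(C=O)ccc1OCc1ccccc1 | intermediate
7 | 1,2-bis(methoxymethoxy)benzene | COCOc1ccccc1OCOC | intermediate
8 | ethylene oxide (oxirane) | C1CO1 | starting material
9 | [2,3-bis(methoxymethoxy)phenyl]lithium | [Li]c1cccc(OCOC)c1OCOC | intermediate
10 | 2-[2,3-bis(methoxymethoxy)phenyl]ethan-1-ol | COCOc1cccc(CCO)c1OCOC | intermediate
11 | 2-[6-bromo-2,3-bis(methoxymethoxy)phenyl]ethan-1-ol | COCOc1ccc(Br)c(CCO)c1OCOC | intermediate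
12 | 2-[6-bromo-2,3-bis(methoxymethoxy)phenyl]acetic acid | COCOc1ccc(Br)c(CC(O)=O)c1OCOC | intermediate
13 | 2-[6-bromo-2,3-bis(methoxymethoxy)phenyl]acetic pivalic anhydride | COCOc1ccc(Br)c(CC(=O)OC(=O)C(C)(C)C)c1OCOC | intermediate
14 | (4R)-4-benzyl-3-{2-[6-bromo-2,3-bis(methoxymethoxy)phenyl]acetyl}-1,3-oxazolidin-2-one | COCOc1ccc(Br)c(CC(=O)N2[C@H](Cc3ccccc3)COC2=O)c1OCOC | intermediate
15 | (Z)-dibutylboron enolate of 14: (Z)-1-[(4R)-4-benzyl-2-oxo-1,3-oxazolidin-3-yl]-2-[6-bromo-2,3-bis(methoxymethoxy)phenyl]ethenyl dibutylborinate | CCCCB(CCCC)O/C(=C\c1c(Br)ccc(OCOC)c1OCOC)N1[C@H](Cc2ccccc2)COC1=O | intermediate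
16 | (4R)-4-benzyl-3-{(2R,3R)-3-[4-(benzyloxy)-3-methoxyphenyl]-2-[6-bromo-2,3-bis(methoxymethoxy)phenyl]-3-hydroxypropanoyl}-1,3-oxazolidin-2-one | O=C(N1[C@H](Cc2ccccc2)COC1=O)[C@H](c1c(Br)ccc(OCOC)c1OCOC)[C@@H](O)c1ccc(OCc2ccccc2)c(OC)c1 | intermediate
17 | (1R,2S)-1-[4-(benzyloxy)-3-methoxyphenyl]-2-[6-bromo-2,3-bis(methoxymethoxy)phenyl]propane-1,3-diol | OC[C@H](c1c(Br)ccc(OCOC)c1OCOC)[C@@H](O)c1ccc(OCc2ccccc2)c(OC)c1 | intermediate
18 | (1R,2S)-1-[4-(benzyloxy)-3-methoxyphenyl]-2-(6-bromo-2,3-dihydroxyphenyl)propane-1,3-diol | OC[C@H](c1c(Br)ccc(O)c1O)[C@@H](O)c1ccc(OCc2ccccc2)c(OC)c1 | intermediate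
19 | (2R,3S)-2-[4-(benzyloxy)-3-methoxyphenyl]-4-bromo-3-(hydroxymethyl)-2,3-dihydro-1-benzofuran-7-ol | COc1cc([C@@H]2Oc3c(O)ccc(Br)c3[C@H]2CO)ccc1OCc1ccccc1 | intermediate
20 | (2R,3S)-2-[4-(benzyloxy)-3-methoxyphenyl]-4-bromo-7-(methoxymethoxy)-3-[(methoxymethoxy)methyl]-2,3-dihydro-1-benzofuran | COc1cc([C@@H]2Oc3c(OCOC)ccc(Br)c3[C@H]2COCOC)ccc1OCc1ccccc1 | intermediate
21 | {(2R,3S)-2-[4-(benzyloxy)-3-methoxyphenyl]-7-(methoxymethoxy)-3-[(methoxymethoxy)methyl]-2,3-dihydro-1-benzofuran-4-yl}lithium | COc1cc([C@@H]2Oc3c(OCOC)ccc([Li])c3[C@H]2COCOC)ccc1OCc1ccccc1 | intermediate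
22 | (2R,3S)-2-[4-(benzyloxy)-3-methoxyphenyl]-7-(methoxymethoxy)-3-[(methoxymethoxy)methyl]-2,3-dihydro-1-benzofuran-4-carboxylic acid | COc1cc([C@@H]2Oc3c(OCOC)ccc(C(O)=O)c3[C@H]2COCOC)ccc1OCc1ccccc1 | intermediate
23 | methyl glycolate (methyl 2-hydroxyacetate) | COC(=O)CO | starting material
24 | methyl 2-(benzyloxy)acetate | COC(=O)COCc1ccccc1 | intermediate
25 | 2-(benzyloxy)-N-methoxy-N-methylacetamide | CON(C)C(=O)COCc1ccccc1 | intermediate
26 | resorcinol (benzene-1,3-diol) | Oc1cccc(O)c1 | starting material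
27 | 1,3-bis(methoxymethoxy)benzene | COCOc1cccc(OCOC)c1 | intermediate
28 | 2-[3,5-bis(methoxymethoxy)phenyl]-4,4,5,5-tetramethyl-1,3,2-dioxaborolane | COCOc1cc(OCOC)cc(c1)B1OC(C)(C)C(C)(C)O1 | intermediate
29 | 3,5-bis(methoxymethoxy)phenol | COCOc1cc(O)cc(OCOC)c1 | intermediate
30 | 1,3,5-tris(methoxymethoxy)benzene | COCOc1cc(OCOC)cc(OCOC)c1 | intermediate
31 | [2,4,6-tris(methoxymethoxy)phenyl]lithium | [Li]c1c(OCOC)cc(OCOC)cc1OCOC | intermediate
32 | 2-(benzyloxy)-1-[2,4,6-tris(methoxymethoxy)phenyl]ethan-1-one | COCOc1cc(OCOC)c(C(=O)COCc2ccccc2)c(OCOC)c1 | intermediate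
33 | 1-{(2R,3S)-2-[4-(benzyloxy)-3-methoxyphenyl]-7-(methoxymethoxy)-3-[(methoxymethoxy)methyl]-2,3-dihydro-1-benzofuran-4-carbonyl}-1H-imidazole | COc1cc([C@@H]2Oc3c(OCOC)ccc(C(=O)n4ccnc4)c3[C@H]2COCOC)ccc1OCc1ccccc1 | intermediate
34 | lithium (Z)-2-(benzyloxy)-1-[2,4,6-tris(methoxymethoxy)phenyl]ethen-1-olate | [Li]O/C(=C\OCc1ccccc1)c1c(OCOC)cc(OCOC)cc1OCOC | intermediate
35 | 2-(benzyloxy)-1-{(2R,3S)-2-[4-(benzyloxy)-3-methoxyphenyl]-7-(methoxymethoxy)-3-[(methoxymethoxy)methyl]-2,3-dihydro-1-benzofuran-4-yl}-3-[2,4,6-tris(methoxymethoxy)phenyl]propane-1,3-dione | COc1cc([C@@H]2Oc3c(OCOC)ccc(C(=O)C(OCc4ccccc4)C(=O)c4c(OCOC)cc(OCOC)cc4OCOC)c3[C@H]2COCOC)ccc1OCc1ccccc1 | intermediate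
36 | 2-(benzyloxy)-1-{(2R,3S)-2-[4-(benzyloxy)-3-methoxyphenyl]-7-hydroxy-3-(hydroxymethyl)-2,3-dihydro-1-benzofuran-4-yl}-3-(2,4,6-trihydroxyphenyl)propane-1,3-dione | COc1cc([C@@H]2Oc3c(O)ccc(C(=O)C(OCc4ccccc4)C(=O)c4c(O)cc(O)cc4O)c3[C@H]2CO)ccc1OCc1ccccc1 | intermediate
37 | 3-(benzyloxy)-2-{(2R,3S)-2-[4-(benzyloxy)-3-methoxyphenyl]-7-hydroxy-3-(hydroxymethyl)-2,3-dihydro-1-benzofuran-4-yl}-5,7-dihydroxy-4H-chromen-4-one | COc1cc([C@@H]2Oc3c(O)ccc(-c4oc5cc(O)cc(O)c5c(=O)c4OCc6ccccc6)c3[C@H]2CO)ccc1OCc1ccccc1 | intermediate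
38 | 2-[(2R,3S)-7-hydroxy-2-(4-hydroxy-3-methoxyphenyl)-3-(hydroxymethyl)-2,3-dihydro-1-benzofuran-4-yl]-3,5,7-trihydroxy-4H-chromen-4-one | COc1cc([C@@H]2Oc3c(O)ccc(-c4oc5cc(O)cc(O)c5c(=O)c4O)c3[C@H]2CO)ccc1O | target

## Step count and risks

Total step count: 23.
Longest linear sequence: 13 steps (steps 5–14, then 21–23; catechol 1 to target 38). The other branches are steps 1–4 (aldehyde 6), steps 15–16 (amide 25) and steps 17–20 (ketone 32).

Three steps most likely to fail:

**Step 7 (regioselectivity of the bromination).** If bromination of 10 gives the 5-bromo isomer (para to the 2-OMOM) in significant amount, the halogen is put in first. The fallback sets out from 7 and comes back at 11. Compound 7 is brominated with NBS in MeCN, where only one monobromide is possible, to give 4-bromo-1,2-bis(methoxymethoxy)benzene F1. F1 is deprotonated with LiN(i-Pr)2 in THF at −78 °C at the single position flanked by Br and OMOM, giving [6-bromo-2,3-bis(methoxymethoxy)phenyl]lithium F2. F2 is trapped at −78 °C with ethylene oxide 8 and BF3·OEt2, which is fast enough to outrun aryne formation, and delivers 11 with the substitution pattern fixed by the deprotonation site rather than by arene electronics.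

**Step 10 (aldol of an imide whose α-aryl group carries two ortho substituents).** If the Br/OMOM-flanked enolate is too hindered to add to 6, the bromine is introduced after ring closure. The fallback sets out from 10 and comes back at 19. Alcohol 10 is oxidised (TEMPO, PhI(OAc)2, MeCN/H2O) to [2,3-bis(methoxymethoxy)phenyl]acetic acid F3. F3 is activated with PivCl/Et3N as its mixed pivalic anhydride F4 and coupled with (R)-4-benzyl-1,3-oxazolidin-2-one/LiCl to the bromine-free imide F5. F5 is converted with Bu2BOTf/i-Pr2NEt into the Z-dibutylboron enolate F6, which adds to aldehyde 6 to give the bromine-free syn-aldol F7. LiBH4 reduction of F7 gives the bromine-free diol F8. HCl in MeOH takes F8 through the bromine-free tetrol F9 to the trans-dihydrobenzofuranol F10. F10 is then brominated with NBS (1.0 equiv) in CH2Cl2 at −40 °C para to the free 7-OH (the same selectivity as in step 2) to give 19.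

**Step 21 (intermolecular C-acylation of a hindered enolate; O-acylation or attack on the benzylic C-3–H would spoil it).** The C–C bond can instead be made intramolecularly by a Baker–Venkataraman acyl shift. The fallback sets out from 32 (with 22) and comes back at 37. Brief methanolysis of 32 (catalytic HCl in MeOH, 0 °C, stopped at the mono-phenol) removes one carbonyl-flanked MOM group and gives 2-(benzyloxy)-1-[2-hydroxy-4,6-bis(methoxymethoxy)phenyl]ethan-1-one F11. F11 is esterified with acid 22 (EDC·HCl, DMAP, CH2Cl2) to the aryl ester F12. KOt-Bu in THF at 0 °C induces the O-to-C acyl transfer and gives the mono-hydroxy diketone F13. Under the conditions of step 22, F13 loses its remaining MOM groups and cyclises through 36 to 37.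

## Further compounds

F1 | step 7 | 4-bromo-1,2-bis(methoxymethoxy)benzene | COCOc1ccc(Br)cc1OCOC
F2 | step 7 | [6-bromo-2,3-bis(methoxymethoxy)phenyl]lithium | [Li]c1c(Br)ccc(OCOC)c1OCOC
F3 | step 10 | [2,3-bis(methoxymethoxy)phenyl]acetic acid | COCOc1cccc(CC(O)=O)c1OCOC
F4 | step 10 | 2-[2,3-bis(methoxymethoxy)phenyl]acetic pivalic anhydride | COCOc1cccc(CC(=O)OC(=O)C(C)(C)C)c1OCOC
F5 | step 10 | (4R)-4-benzyl-3-{2-[2,3-bis(methoxymethoxy)phenyl]acetyl}-1,3-oxazolidin-2-one | COCOc1cccc(CC(=O)N2[C@H](Cc3ccccc3)COC2=O)c1OCOC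
F6 | step 10 | (Z)-1-[(4R)-4-benzyl-2-oxo-1,3-oxazolidin-3-yl]-2-[2,3-bis(methoxymethoxy)phenyl]ethenyl dibutylborinate | CCCCB(CCCC)O/C(=C\c1cccc(OCOC)c1OCOC)N1[C@H](Cc2ccccc2)COC1=O
F7 | step 10 | (4R)-4-benzyl-3-{(2R,3R)-3-[4-(benzyloxy)-3-methoxyphenyl]-2-[2,3-bis(methoxymethoxy)phenyl]-3-hydroxypropanoyl}-1,3-oxazolidin-2-one | O=C(N1[C@H](Cc2ccccc2)COC1=O)[C@H](c1cccc(OCOC)c1OCOC)[C@@H](O)c1ccc(OCc2ccccc2)c(OC)c1
F8 | step 10 | (1R,2S)-1-[4-(benzyloxy)-3-methoxyphenyl]-2-[2,3-bis(methoxymethoxy)phenyl]propane-1,3-diol | OC[C@H](c1cccc(OCOC)c1OCOC)[C@@H](O)c1ccc(OCc2ccccc2)c(OC)c1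
F9 | step 10 | (1R,2S)-1-[4-(benzyloxy)-3-methoxyphenyl]-2-(2,3-dihydroxyphenyl)propane-1,3-diol | OC[C@H](c1cccc(O)c1O)[C@@H](O)c1ccc(OCc2ccccc2)c(OC)c1
F10 | step 10 | (2R,3S)-2-[4-(benzyloxy)-3-methoxyphenyl]-3-(hydroxymethyl)-2,3-dihydro-1-benzofuran-7-ol | COc1cc([C@@H]2Oc3c(O)cccc3[C@H]2CO)ccc1OCc1ccccc1
F11 | step 21 | 2-(benzyloxy)-1-[2-hydroxy-4,6-bis(methoxymethoxy)phenyl]ethan-1-one | COCOc1cc(O)c(C(=O)COCc2ccccc2)c(OCOC)c1
F12 | step 21 | 2-[2-(benzyloxy)acetyl]-3,5-bis(methoxymethoxy)phenyl (2R,3S)-2-[4-(benzyloxy)-3-methoxyphenyl]-7-(methoxymethoxy)-3-[(methoxymethoxy)methyl]-2,3-dihydro-1-benzofuran-4-carboxylate | COc1cc([C@@H]2Oc3c(OCOC)ccc(C(=O)Oc4cc(OCOC)cc(OCOC)c4C(=O)COCc5ccccc5)c3[C@H]2COCOC)ccc1OCc1ccccc1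
F13 | step 21 | 2-(benzyloxy)-1-{(2R,3S)-2-[4-(benzyloxy)-3-methoxyphenyl]-7-(methoxymethoxy)-3-[(methoxymethoxy)methyl]-2,3-dihydro-1-benzofuran-4-yl}-3-[2-hydroxy-4,6-bis(methoxymethoxy)phenyl]propane-1,3-dione | COc1cc([C@@H]2Oc3c(OCOC)ccc(C(=O)C(OCc4ccccc4)C(=O)c5c(O)cc(OCOC)cc5OCOC)c3[C@H]2COCOC)ccc1OCc1ccccc1
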